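The route rests on cutting the diarylmethane bond between the C7 methylene carbon of the quinolin-2-one and C1' of the guaiacyl ring. The key step exploits the ortho pairing of the C8 oxygen and the C7–CH2 carbon on the benzo ring. A phenolic Mannich base, 7-(dimethylaminomethyl)-8-hydroxy-3-methoxyquinolin-2(1H)-one, expels dimethylamine to give the C8=O/C7=CH2 ortho-quinone methide. Its exocyclic carbon takes up an aryl-rhodium species made from 4-benzyloxy-3-methoxyphenylboronic acid. One operation forges the bond with boron-defined regiochemistry, rearomatises the ring and unveils only the C8 phenol. That phenol is then sulfated while the guaiacyl phenol stays benzylated until the last step.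

Key step: step 4

Remark: scolopendrine has no stereocentre, stereogenic axis or configured double bond. The SMILES therefore describes one achiral compound and no step has to control configuration. The free hydrogen sulfate as drawn is taken as the final form.

Step 1
Reactants: 1 7-bromoisatin (7-bromo-1H-indole-2,3-dione)
Product: 3 8-bromo-3-methoxyquinolin-2(1H)-one, via 8-bromo-3-hydroxyquinolin-2(1H)-one 2 (not isolated)
Conditions: TMSCHN2 (2 M in hexanes, 3 equiv), Et3N, EtOH, 0 °C to rt
Reagents that add atoms: (trimethylsilyl)diazomethane C[Si](C)(C)C=[N+]=[N-]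
Why: Eistert-type ring expansion, in which diazomethane released from TMSCHN2 adds to the C3 ketone of the isatin, the aryl carbon migrates with loss of N2 to give the 3-hydroxy-2-quinolone 2, and a second equivalent should O-methylate its acidic enol OH in preference to the lactam NH.

Step 2
Reactants: 3 8-bromo-3-methoxyquinolin-2(1H)-one
Product: 4 8-hydroxy-3-methoxyquinolin-2(1H)-one
Conditions: tBuBrettPhos Pd G3 (2 mol %), KOH (4 equiv), 1,4-dioxane/H2O, 80 °C; then 1 M HCl to pH 5
Reagents that add atoms: potassium hydroxide [K+].[OH-]
Why: Buchwald–Hartwig-type Pd-catalysed C–O coupling of an aryl bromide with hydroxide, in which the bulky biaryl phosphine favours C–O reductive elimination while the 3-methoxy-2-quinolone is inert to aqueous base.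

Step 3
Reactants: 4 8-hydroxy-3-methoxyquinolin-2(1H)-one
Product: 5 7-[(dimethylamino)methyl]-8-hydroxy-3-methoxyquinolin-2(1H)-one
Conditions: 37% aq. CH2O (1.1 equiv), 40% aq. Me2NH (1.2 equiv), EtOH, 60 °C
Reagents that add atoms: formaldehyde C=O; dimethylamine CNC
Why: Phenolic Mannich reaction, in which hydrogen bonding of the aminol/iminium to the C8 hydroxyl should deliver the electrophile to the free ortho carbon C7, as is usual for 8-hydroxyquinolines, and any aminomethylation at N1 is reversible.

Step 4
Reactants: 5 7-[(dimethylamino)methyl]-8-hydroxy-3-methoxyquinolin-2(1H)-one; 6 4-(benzyloxy)-3-methoxyphenylboronic acid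
Product: 8 7-[4-(benzyloxy)-3-methoxybenzyl]-8-hydroxy-3-methoxyquinolin-2(1H)-one, via ortho-quinone methide 7 (not isolated)
Conditions: [Rh(OH)(cod)]2 (2.5 mol %), 6 (2 equiv), 1,4-dioxane/H2O (10:1), 100 °C, N2 sweep
Reagents that add atoms: none
Why: Heating the Mannich base, whose phenol O and amine N can bind the boronic acid, expels dimethylamine and gives the ortho-quinone methide 7 (C8=O, C7=CH2), while Rh–OH transmetallates with 6 to an aryl–Rh(I) species. The aryl–Rh adds 1,4 to the O=C8–C7=CH2 unit at the exocyclic carbon, which forms the CH2–aryl bond and rearomatises the benzo ring to a rhodium phenoxide that water protonates, returning Rh–OH. The closest known reaction type is the rhodium-catalysed conjugate arylation (Hayashi–Miyaura type) of ortho-quinone methides released in situ from ortho-hydroxybenzylamines with arylboron reagents. No ring is closed and no stereocentre is formed. The step needs site selectivity on the guaiacyl ring, fixed by boron sitting para to the benzyloxy group, and chemoselectivity for the methide carbon over the C3=C4 bond of the pyridone ring, secured because only attack at CH2 regains benzenoid aromaticity. Re-addition of amine and hydration of 7 are reversible, so the irreversible aryl transfer should drain the equilibrium, and the absence of free 4 avoids methylene-bridged dimers.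

Step 5
Reactants: 8 7-[4-(benzyloxy)-3-methoxybenzyl]-8-hydroxy-3-methoxyquinolin-2(1H)-one
Product: 9 sodium 7-[4-(benzyloxy)-3-methoxybenzyl]-3-methoxy-2-oxo-1,2-dihydroquinolin-8-yl sulfate
Conditions: SO3·pyridine (4 equiv), pyridine, 50 °C; then aq. NaHCO3, C18 chromatography
Reagents that add atoms: sulfur trioxide–pyridine complex O=S(=O)([O-])[n+]1ccccc1; sodium hydrogen carbonate [Na+].OC([O-])=O
Why: O-sulfation of a phenol with an SO3–amine complex, in which C8–OH is the only free phenol because the guaiacyl oxygen is benzylated, and any adduct at the lactam is hydrolysed in the bicarbonate work-up.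

Step 6
Reactants: 9 sodium 7-[4-(benzyloxy)-3-methoxybenzyl]-3-methoxy-2-oxo-1,2-dihydroquinolin-8-yl sulfate
Product: 11 scolopendrine, via sodium salt of scolopendrine 10 (not isolated)
Conditions: H2 (1 atm), 10% Pd/C, MeOH, rt; filter, concentrate; then 1 M HCl (1 equiv), H2O, 0 °C, C18 desalting, lyophilisation
Reagents that add atoms: none
Why: Hydrogenolysis of the benzyl aryl ether, which leaves aryl sulfate salts, the diarylmethane and the aromatic 2-quinolone untouched, followed by brief cold protonation of the sulfate.

Compound list
1 | 7-bromoisatin | O=C1Nc2c(Br)cccc2C1=O | starting material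
2 | 8-bromo-3-hydroxyquinolin-2(1H)-one | Oc1cc2cccc(Br)c2[nH]c1=O | intermediate
3 | 8-bromo-3-methoxyquinolin-2(1H)-one | COc1cc2cccc(Br)c2[nH]c1=O | intermediate
4 | 8-hydroxy-3-methoxyquinolin-2(1H)-one | COc1cc2cccc(O)c2[nH]c1=O | intermediate
5 | 7-[(dimethylamino)methyl]-8-hydroxy-3-methoxyquinolin-2(1H)-one | COc1cc2ccc(CN(C)C)c(O)c2[nH]c1=O | intermediate
6 | 4-(benzyloxy)-3-methoxyphenylboronic acid | COc1cc(B(O)O)ccc1OCc1ccccc1 | starting material
7 | 3-methoxy-7-methylidenequinoline-2,8(1H,7H)-dione (ortho-quinone methide) | C=C1C=CC2=C(NC(=O)C(OC)=C2)C1=O | intermediate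
8 | 7-[4-(benzyloxy)-3-methoxybenzyl]-8-hydroxy-3-methoxyquinolin-2(1H)-one | COc1cc(Cc2ccc3cc(OC)c(=O)[nH]c3c2O)ccc1OCc1ccccc1 | intermediate
9 | sodium 7-[4-(benzyloxy)-3-methoxybenzyl]-3-methoxy-2-oxo-1,2-dihydroquinolin-8-yl sulfate | COc1cc(Cc2ccc3cc(OC)c(=O)[nH]c3c2OS(=O)(=O)[O-])ccc1OCc1ccccc1.[Na+] | intermediate
10 | sodium 7-(4-hydroxy-3-methoxybenzyl)-3-methoxy-2-oxo-1,2-dihydroquinolin-8-yl sulfate | COc1cc(Cc2ccc3cc(OC)c(=O)[nH]c3c2OS(=O)(=O)[O-])ccc1O.[Na+] | intermediate
11 | scolopendrine, 7-(4-hydroxy-3-methoxybenzyl)-3-methoxy-2-oxo-1,2-dihydroquinolin-8-yl hydrogen sulfate | COc1cc(Cc2ccc3cc(OC)c(=O)[nH]c3c2OS(=O)(=O)O)ccc1O | target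

Total step count: 6. Longest linear sequence: 6 steps (1 to 11); boronic acid 6 enters as purchased.

Steps most likely to fail

Step 4. The neutral Mannich base may release the methide too slowly. The methide may also condense with itself faster than the aryl group is transferred, and 6 may protodeboronate. The fallback avoids a free methide and uses π-benzyl palladium chemistry. It sets out from 5. Boiling acetic anhydride exchanges the amine for acetate and acetylates the phenol, which should give 8-acetoxy-7-(acetoxymethyl)-3-methoxyquinolin-2(1H)-one F1. A Suzuki–Miyaura coupling of this benzylic acetate with 6 ([Pd(allyl)Cl]2, 1,5-bis(diphenylphosphino)pentane, K2CO3, t-AmOH, 80 °C) should give 7-[4-(benzyloxy)-3-methoxybenzyl]-3-methoxy-2-oxo-1,2-dihydroquinolin-8-yl acetate F2. Methanolysis (K2CO3, MeOH, rt) frees the C8 phenol and the route is rejoined at 8.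

Step 3. The electrophile may attack para to the hydroxyl (C5), or aminomethylation may occur twice. The fallback replaces the hydrogen-bond-guided Mannich reaction by a chelation-controlled formylation. It sets out from 4. A Casnati–Skattebøl ortho-formylation (MgCl2, Et3N, paraformaldehyde, MeCN, reflux) delivers formaldehyde from the magnesium phenoxide only to C7. This should give 8-hydroxy-3-methoxy-2-oxo-1,2-dihydroquinoline-7-carbaldehyde F3. Reductive amination (Me2NH, NaBH(OAc)3, 1,2-dichloroethane, rt) comes back to the route at 5.

Step 2. The N1/O8 chelating product may deactivate the catalyst, or hydrodebromination may compete. The fallback replaces catalytic C–O coupling by stoichiometric metalation and oxidation. It sets out from 3. Deprotonation of N1–H (NaH, THF, 0 °C) is followed by bromine–lithium exchange (n-BuLi, −78 °C), a quench with B(OMe)3 and an aqueous acid work-up. This should give (3-methoxy-2-oxo-1,2-dihydroquinolin-8-yl)boronic acid F4. Oxidation (H2O2, aq. NaOH, 0 °C) comes back to the route at 4.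

Further compounds
F1 | step 4 | 8-acetoxy-7-(acetoxymethyl)-3-methoxyquinolin-2(1H)-one | COc1cc2ccc(COC(C)=O)c(OC(C)=O)c2[nH]c1=O
F2 | step 4 | 7-[4-(benzyloxy)-3-methoxybenzyl]-3-methoxy-2-oxo-1,2-dihydroquinolin-8-yl acetate | COc1cc(Cc2ccc3cc(OC)c(=O)[nH]c3c2OC(C)=O)ccc1OCc1ccccc1
F3 | step 3 | 8-hydroxy-3-methoxy-2-oxo-1,2-dihydroquinoline-7-carbaldehyde | COc1cc2ccc(C=O)c(O)c2[nH]c1=O
F4 | step 2 | (3-methoxy-2-oxo-1,2-dihydroquinolin-8-yl)boronic acid | COc1cc2cccc(B(O)O)c2[nH]c1=O
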